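**Retrosynthetic overview**

1. Target 31 ⇐ tetra-MOM flavanonol 30 (MOM removal). The chromanone C ring of 30 ⇐ α-ketol 1,2-shift ring expansion of dihydrobenzofuran hydroxy aldehyde 29 (C2 migrates from C3 to the formyl carbon).
2. 29 ⇐ spiro-epoxy lactol 28 (phenoxide opens the epoxide, setting C2 by inversion) ⇐ spiro-epoxy lactone 27 ⇐ coumarandione 19 + chiral benzylsulfonium ylide 26 (B ring from resorcinol + formaldehyde).
3. 19 ⇐ phenol 16 + oxalyl chloride (C3 and C4 of the target). 16 ⇐ bromophenol 8 + (R)-lavandulyl iodide 14 (Evans deconjugative prenylation of a senecioyl imide).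
4. 8 ⇐ resorcinol: MOM protection, ortho-lithiation/prenylation between the oxygens, Ir C–H borylation/oxidation for the third oxygen (the only free OH, the future O1), ortho-bromination.
5. Ring order: rings A and B come from resorcinol; five-membered lactone (step 10) → oxirane (step 14) → dihydrofuran → six-membered pyranone by ring expansion (both in step 16).

Abbreviations: MOM = methoxymethyl; prenyl = 3-methylbut-2-en-1-yl; (S)-lavandulyl = (2S)-5-methyl-2-(prop-1-en-2-yl)hex-4-en-1-yl.

Assumption: the (1S,4S,5S) enantiomer of isothiocineole is taken to be the one whose benzylsulfonium ylide gives the (S)-configured benzylic epoxide carbon; if the sense is the reverse, its mirror image (from the other limonene enantiomer) is used and nothing else changes.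

**Route**

Step 1
Reactants: 1 resorcinol
Product: 2 1,3-bis(methoxymethoxy)benzene
Conditions: MOMCl (2.5 eq), i-Pr2NEt, CH2Cl2, 0 °C→rt
Reagents that add atoms: chloromethyl methyl ether, COCCl
Why: O-alkylation of both phenols (MOM acetal protection); the MOM ethers later direct lithiation and come off together at the end.

Step 2
Reactants: 2 1,3-bis(methoxymethoxy)benzene; 3 prenyl bromide (1-bromo-3-methylbut-2-ene)
Product: 5 1,3-bis(methoxymethoxy)-2-prenylbenzene, via aryllithium 4 (not isolated)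
Conditions: n-BuLi, THF, 0 °C→rt; CuI (10 mol%), 3, −78 °C→rt
Reagents that add atoms: none
Why: Directed ortho-metalation at C2 between the two MOM ethers, then copper-assisted SN2 allylation puts the prenyl group on the future C6.

Step 3
Reactants: 5 1,3-bis(methoxymethoxy)-2-prenylbenzene
Product: 7 3,5-bis(methoxymethoxy)-4-prenylphenol, via arylboronate 6 (not isolated)
Conditions: [Ir(OMe)(cod)]2 (1.5 mol%), dtbpy (3 mol%), B2pin2, THF, 80 °C; then 30% H2O2, aq NaOH, 0 °C
Reagents that add atoms: hydrogen peroxide, OO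
Why: Sterically controlled Ir-catalysed C–H borylation at the only C–H flanked by two hydrogens, then boronate oxidation, gives the third ring oxygen as the single free phenol (future O1); H2O2/NaOH does not touch the trisubstituted alkene.

Step 4
Reactants: 7 3,5-bis(methoxymethoxy)-4-prenylphenol
Product: 8 2-bromo-3,5-bis(methoxymethoxy)-4-prenylphenol
Conditions: NBS (1.0 eq), i-Pr2NH (10 mol%), CH2Cl2, −78 °C
Reagents that add atoms: N-bromosuccinimide, O=C1CCC(=O)N1Br
Why: Electrophilic aromatic bromination ortho to the free phenol (the two ortho sites are equivalent and far more nucleophilic than the alkene at −78 °C).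

Step 5
Reactants: 9 3-methylbut-2-enoyl chloride
Product: 10 (4R)-4-benzyl-3-(3-methylbut-2-enoyl)-1,3-oxazolidin-2-one
Conditions: (R)-4-benzyl-1,3-oxazolidin-2-one, n-BuLi, THF, −78 °C; then 9
Reagents that add atoms: (R)-4-benzyl-1,3-oxazolidin-2-one, O=C1N[C@H](Cc2ccccc2)CO1
Why: N-acylation of the lithiated Evans auxiliary.

Step 6
Reactants: 10 (4R)-4-benzyl-3-(3-methylbut-2-enoyl)-1,3-oxazolidin-2-one; 3 prenyl bromide
Product: 12 (4R)-4-benzyl-3-[(2R)-5-methyl-2-(prop-1-en-2-yl)hex-4-enoyl]-1,3-oxazolidin-2-one, via sodium dienolate 11 (not isolated)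
Conditions: NaHMDS, THF, −78 °C; 3, −78→−40 °C
Reagents that add atoms: none
Why: Evans deconjugative α-alkylation: γ-deprotonation gives the chelated Z-dienolate, which is prenylated at Cα on the face opposite the benzyl group, setting the (2R) lavandulyl centre.

Step 7
Reactants: 12 (4R)-4-benzyl-3-[(2R)-5-methyl-2-(prop-1-en-2-yl)hex-4-enoyl]-1,3-oxazolidin-2-one
Product: 13 (R)-lavandulol [(2R)-5-methyl-2-(prop-1-en-2-yl)hex-4-en-1-ol]
Conditions: LiBH4, Et2O, H2O (1 eq), 0 °C
Reagents that add atoms: none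
Why: Reductive cleavage of the imide to the primary alcohol without touching the β,γ-alkene or the stereocentre; the auxiliary is recovered.

Step 8
Reactants: 13 (R)-lavandulol
Product: 14 (R)-lavandulyl iodide [(3R)-3-(iodomethyl)-2,6-dimethylhepta-1,5-diene]
Conditions: I2, PPh3, imidazole, CH2Cl2, 0 °C
Reagents that add atoms: iodine, II
Why: Appel-type iodination at the primary carbon; the adjacent stereocentre is not involved.

Step 9
Reactants: 8 2-bromo-3,5-bis(methoxymethoxy)-4-prenylphenol; 14 (R)-lavandulyl iodide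
Product: 16 2-[(S)-lavandulyl]-3,5-bis(methoxymethoxy)-4-prenylphenol, via dilithio aryl phenoxide 15 (not isolated)
Conditions: n-BuLi (1.0 eq) then t-BuLi (2.1 eq), THF, −78 °C; DMPU, 14, −78→0 °C; H2O
Reagents that add atoms: none
Why: O-deprotonation and Br/Li exchange give the ortho-lithiated phenoxide, whose SN2 alkylation by the primary iodide places the lavandulyl group between O1 and the 7-OMOM group; the stereocentre is untouched and only its CIP label changes from R to S.

Step 10
Reactants: 16 2-[(S)-lavandulyl]-3,5-bis(methoxymethoxy)-4-prenylphenol; 17 oxalyl chloride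
Product: 19 7-[(S)-lavandulyl]-4,6-bis(methoxymethoxy)-5-prenyl-1-benzofuran-2,3-dione, via aryl chlorooxalate 18 (not isolated)
Conditions: (COCl)2 (1.2 eq), 2,6-lutidine (2.2 eq), CH2Cl2, −20 °C→reflux
Reagents that add atoms: none
Why: O-acylation of the only free phenol, then intramolecular Friedel–Crafts acylation at the only free ring position (ortho and para to OMOM), forms the five-membered keto lactone and fixes which oxygen becomes O1.

Step 11
Reactants: 2 1,3-bis(methoxymethoxy)benzene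
Product: 20 1-bromo-2,4-bis(methoxymethoxy)benzene
Conditions: NBS, MeCN, 0 °C
Reagents that add atoms: N-bromosuccinimide, O=C1CCC(=O)N1Br
Why: Electrophilic bromination para to one OMOM and ortho to the other (C4), the less hindered activated site.

Step 12
Reactants: 20 1-bromo-2,4-bis(methoxymethoxy)benzene; 21 formaldehyde (as paraformaldehyde)
Product: 23 [2,4-bis(methoxymethoxy)phenyl]methanol, via aryllithium 22 (not isolated)
Conditions: n-BuLi, THF, −78 °C; (CH2O)n, −78 °C→rt; H2O
Reagents that add atoms: none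
Why: Bromine–lithium exchange and addition to formaldehyde bring in the carbon that becomes C2.

Step 13
Reactants: 23 [2,4-bis(methoxymethoxy)phenyl]methanol
Product: 25 (1S,4S,5S)-6-[2,4-bis(methoxymethoxy)benzyl]-4,7,7-trimethyl-6-thiabicyclo[3.2.1]octan-6-ium tetrafluoroborate, via benzyl bromide 24 (not isolated)
Conditions: CBr4, PPh3, CH2Cl2, 0 °C; then (1S,4S,5S)-isothiocineole, NaBF4, CH2Cl2/H2O, rt
Reagents that add atoms: (1S,4S,5S)-isothiocineole, C[C@H]1CC[C@H]2C[C@@H]1SC2(C)C; sodium tetrafluoroborate, [Na+].F[B-](F)(F)F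
Why: Neutral Appel bromination (MOM-safe), then S-alkylation of the chiral sulfide and anion exchange, gives the benzylsulfonium salt.

Step 14
Reactants: 19 7-[(S)-lavandulyl]-4,6-bis(methoxymethoxy)-5-prenyl-1-benzofuran-2,3-dione; 25 sulfonium tetrafluoroborate
Product: 27 (3'S)-3'-[2,4-bis(methoxymethoxy)phenyl]-7-[(S)-lavandulyl]-4,6-bis(methoxymethoxy)-5-prenyl-2H-spiro[1-benzofuran-3,2'-oxiran]-2-one (both spiro epimers), via sulfonium ylide 26 (not isolated)
Conditions: KHMDS, THF, −78 °C; then 19, −78→−20 °C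
Reagents that add atoms: none
Why: Corey–Chaykovsky epoxidation of the activated C3 ketone with a chiral sulfur ylide; the ylide face control sets the benzylic carbon as (S), and the spiro carbon need not be controlled because it becomes the C4 carbonyl later.

Step 15
Reactants: 27 spiro-epoxy lactone
Product: 28 (3'S)-3'-[2,4-bis(methoxymethoxy)phenyl]-7-[(S)-lavandulyl]-4,6-bis(methoxymethoxy)-5-prenyl-2H-spiro[1-benzofuran-3,2'-oxiran]-2-ol (lactol, epimer mixture)
Conditions: DIBAL-H (1.1 eq), CH2Cl2, −78 °C; Rochelle salt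
Reagents that add atoms: none
Why: Partial reduction of the aryl lactone to the lactol (the tetrahedral aluminate is stable at −78 °C), which gives the masked aldehyde and leaves the epoxide intact.

Step 16
Reactants: 28 spiro-epoxy lactol
Product: 30 (2R,3R)-2-[2,4-bis(methoxymethoxy)phenyl]-3-hydroxy-8-[(S)-lavandulyl]-5,7-bis(methoxymethoxy)-6-prenylchroman-4-one, via hydroxy aldehyde 29 (not isolated)
Conditions: Cs2CO3 (0.2 eq), MeCN, 0→45 °C, Ar
Reagents that add atoms: none
Why: Proposed new method: carbonate opens the lactol to the phenoxide and epoxy aldehyde, the phenoxide attacks the benzylic epoxide carbon with inversion (as in the known closure of 2-hydroxystilbene oxides to dihydrobenzofuranols) so that both spiro epimers give (2R)-29, and the tertiary alkoxide next to the formyl group then undergoes an anionic α-ketol 1,2-shift of C2 with retention, expanding the dihydrobenzofuran to the chroman-4-one; the driving force is the conjugated aryl ketone in a six-membered ring, the electron-rich aryl is a poor migrating group under anionic conditions, the new C3 centre settles as the trans (3R) isomer through its enolisable hydrogen, and the closest known reaction type is the α-ketol ring expansion of α-hydroxy aldehydes and ketones (for example steroid D-homoannulation).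

Step 17
Reactants: 30 tetra-MOM flavanonol
Product: 31 (2R,3R)-2-(2,4-dihydroxyphenyl)-3,5,7-trihydroxy-8-[(2S)-5-methyl-2-(prop-1-en-2-yl)hex-4-en-1-yl]-6-(3-methylbut-2-en-1-yl)chroman-4-one (target)
Conditions: HCl (1.25 M in MeOH), 40 °C
Reagents that add atoms: none
Why: Acid-catalysed acetal exchange removes the four aryl MOM groups; dilute acid and low temperature are chosen to avoid chroman formation from the prenyl and lavandulyl alkenes and to keep C2 intact.

**Compound list**

1 | resorcinol | Oc1cccc(O)c1 | starting material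
2 | 1,3-bis(methoxymethoxy)benzene | COCOc1cccc(OCOC)c1 | intermediate
3 | prenyl bromide (1-bromo-3-methylbut-2-ene) | CC(C)=CCBr | starting material
4 | 2-lithio-1,3-bis(methoxymethoxy)benzene | COCOc1cccc(OCOC)c1[Li] | intermediate
5 | 1,3-bis(methoxymethoxy)-2-prenylbenzene | COCOc1cccc(OCOC)c1CC=C(C)C | intermediate
6 | 2-[3,5-bis(methoxymethoxy)-4-prenylphenyl]-4,4,5,5-tetramethyl-1,3,2-dioxaborolane | COCOc1cc(B2OC(C)(C)C(C)(C)O2)cc(OCOC)c1CC=C(C)C | intermediate
7 | 3,5-bis(methoxymethoxy)-4-prenylphenol | COCOc1cc(O)cc(OCOC)c1CC=C(C)C | intermediate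
8 | 2-bromo-3,5-bis(methoxymethoxy)-4-prenylphenol | COCOc1cc(O)c(Br)c(OCOC)c1CC=C(C)C | intermediate
9 | 3-methylbut-2-enoyl chloride | CC(C)=CC(=O)Cl | starting material
10 | (4R)-4-benzyl-3-(3-methylbut-2-enoyl)-1,3-oxazolidin-2-one | CC(C)=CC(=O)N1[C@H](Cc2ccccc2)COC1=O | intermediate
11 | sodium (Z)-dienolate of 10 | C=C(C)/C=C(\[O-])N1[C@H](Cc2ccccc2)COC1=O.[Na+] | intermediate
12 | (4R)-4-benzyl-3-[(2R)-5-methyl-2-(prop-1-en-2-yl)hex-4-enoyl]-1,3-oxazolidin-2-one | C=C(C)[C@@H](CC=C(C)C)C(=O)N1[C@H](Cc2ccccc2)COC1=O | intermediate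
13 | (R)-lavandulol, (2R)-5-methyl-2-(prop-1-en-2-yl)hex-4-en-1-ol | C=C(C)[C@@H](CC=C(C)C)CO | intermediate
14 | (R)-lavandulyl iodide, (3R)-3-(iodomethyl)-2,6-dimethylhepta-1,5-diene | C=C(C)[C@@H](CC=C(C)C)CI | intermediate
15 | dilithium salt of 8 (O-Li and C2-Li) | [Li]Oc1cc(OCOC)c(CC=C(C)C)c(OCOC)c1[Li] | intermediate
16 | 2-[(S)-lavandulyl]-3,5-bis(methoxymethoxy)-4-prenylphenol | C=C(C)[C@@H](CC=C(C)C)Cc1c(O)cc(OCOC)c(CC=C(C)C)c1OCOC | intermediate
17 | oxalyl chloride | O=C(Cl)C(=O)Cl | starting material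
18 | aryl chlorooxalate of 16 | C=C(C)[C@@H](CC=C(C)C)Cc1c(OC(=O)C(=O)Cl)cc(OCOC)c(CC=C(C)C)c1OCOC | intermediate
19 | 7-[(S)-lavandulyl]-4,6-bis(methoxymethoxy)-5-prenyl-1-benzofuran-2,3-dione | C=C(C)[C@@H](CC=C(C)C)Cc1c2OC(=O)C(=O)c2c(OCOC)c(CC=C(C)C)c1OCOC | intermediate
20 | 1-bromo-2,4-bis(methoxymethoxy)benzene | COCOc1ccc(Br)c(OCOC)c1 | intermediate
21 | formaldehyde (used as paraformaldehyde) | C=O | starting material
22 | 2,4-bis(methoxymethoxy)phenyllithium | COCOc1ccc([Li])c(OCOC)c1 | intermediate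
23 | [2,4-bis(methoxymethoxy)phenyl]methanol | COCOc1ccc(CO)c(OCOC)c1 | intermediate
24 | 1-(bromomethyl)-2,4-bis(methoxymethoxy)benzene | COCOc1ccc(CBr)c(OCOC)c1 | intermediate
25 | (1S,4S,5S)-6-[2,4-bis(methoxymethoxy)benzyl]-4,7,7-trimethyl-6-thiabicyclo[3.2.1]octan-6-ium tetrafluoroborate (configuration at S not specified) | C[C@H]1CC[C@H]2C[C@@H]1[S+](Cc1ccc(OCOC)cc1OCOC)C2(C)C.F[B-](F)(F)F | intermediate
26 | sulfonium benzylide from 25 | C[C@H]1CC[C@H]2C[C@@H]1[S+]([CH-]c1ccc(OCOC)cc1OCOC)C2(C)C | intermediate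
27 | (3'S)-3'-[2,4-bis(methoxymethoxy)phenyl]-7-[(S)-lavandulyl]-4,6-bis(methoxymethoxy)-5-prenyl-2H-spiro[1-benzofuran-3,2'-oxiran]-2-one (spiro carbon: both epimers) | C=C(C)[C@@H](CC=C(C)C)Cc1c2OC(=O)C3(O[C@H]3c4ccc(OCOC)cc4OCOC)c2c(OCOC)c(CC=C(C)C)c1OCOC | intermediate
28 | lactol of 27, 2H-spiro[1-benzofuran-3,2'-oxiran]-2-ol (spiro and lactol carbons: epimer mixture) | C=C(C)[C@@H](CC=C(C)C)Cc1c2OC(O)C3(O[C@H]3c4ccc(OCOC)cc4OCOC)c2c(OCOC)c(CC=C(C)C)c1OCOC | intermediate
29 | (2R)-2-[2,4-bis(methoxymethoxy)phenyl]-3-hydroxy-7-[(S)-lavandulyl]-4,6-bis(methoxymethoxy)-5-prenyl-2,3-dihydro-1-benzofuran-3-carbaldehyde (C3: both epimers) | C=C(C)[C@@H](CC=C(C)C)Cc1c2O[C@H](c3ccc(OCOC)cc3OCOC)C(O)(C=O)c2c(OCOC)c(CC=C(C)C)c1OCOC | intermediate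
30 | (2R,3R)-2-[2,4-bis(methoxymethoxy)phenyl]-3-hydroxy-8-[(S)-lavandulyl]-5,7-bis(methoxymethoxy)-6-prenylchroman-4-one | C=C(C)[C@@H](CC=C(C)C)Cc1c(OCOC)c(CC=C(C)C)c(OCOC)c2c1O[C@H](c1ccc(OCOC)cc1OCOC)[C@@H](O)C2=O | intermediate
31 | (2R,3R)-2-(2,4-dihydroxyphenyl)-3,5,7-trihydroxy-8-[(2S)-5-methyl-2-(prop-1-en-2-yl)hex-4-en-1-yl]-6-(3-methylbut-2-en-1-yl)chroman-4-one | C=C(C)[C@@H](CC=C(C)C)Cc1c(O)c(CC=C(C)C)c(O)c2c1O[C@H](c1ccc(O)cc1O)[C@@H](O)C2=O | target

**Step count**

Total steps: 17. Longest linear sequence: 10 (steps 1, 2, 3, 4, 9, 10, 14, 15, 16, 17; the lavandulyl branch 5, 6, 7, 8, 9, 10, 14–17 is equally long).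

**Three steps most likely to fail**

Step 16 (the proposed new cascade). Possible failures: the epoxide opens but the hydroxy aldehyde does not shift; the aryl group migrates instead, which would put a ketone next to C2 and erode its configuration; or base opens the product ring. The fallback uses only known flavonoid chemistry and needs no rearrangement. It sets out from phenol 16 and comes back at 30. Phenol 16 is ortho-formylated (MgCl2, Et3N, paraformaldehyde, MeCN) to salicylaldehyde F1. MeMgBr gives carbinol F2, and MnO2 gives 2'-hydroxyacetophenone F3. Claisen–Schmidt condensation (KOH, EtOH) with 2,4-bis(methoxymethoxy)benzaldehyde F4 (MnO2 oxidation of 23) gives (E)-chalcone F5, which is silylated (TBSCl, imidazole) to silyl ether F6. Juliá–Colonna epoxidation (poly-L-leucine, urea–H2O2, DBU, THF) is selective for the enone over the isolated alkenes and gives (2R,3S)-epoxy ketone F7. Buffered desilylation (TBAF, AcOH) frees phenol epoxide F8, which closes 6-endo on mild acid (PPTS, CH2Cl2) with inversion at the benzylic carbon to give 30.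

Step 14 (ylide epoxidation of the keto lactone). Possible failures: the ylide acylates at the lactone carbonyl instead of adding to the ketone, the electron-rich ketone is too unreactive, or the ee is low. The fallback sets out from benzyl bromide 24 and coumarandione 19 and comes back at 27. PPh3 in toluene converts 24 into phosphonium bromide F9. Its ylide (KOt-Bu, THF) olefinates the C3 ketone of 19 in a Wittig reaction to give 3-benzylidene lactone F10 (E/Z). Catalytic asymmetric nucleophilic epoxidation of this electron-poor alkene (TBHP with a cinchona-derived phase-transfer catalyst or a diarylprolinol) gives 27.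

Step 9 (aryl–lavandulyl bond). Possible failures: slow SN2 at the β-branched iodide with a hindered aryllithium, or E2 elimination to a diene. The fallback reverses the polarity; it sets out from bromophenol 8 and iodide 14 and comes back at 16. Zinc insertion (Zn dust, LiCl, THF) turns 14 into lavandulylzinc iodide F11. Phenol 8 is deprotonated with NaH and coupled with F11 under Negishi conditions (Pd(OAc)2, CPhos, THF, 40 °C) to give 16.

**Further compounds**

F1 | step 16 | 2-hydroxy-3-[(S)-lavandulyl]-4,6-bis(methoxymethoxy)-5-prenylbenzaldehyde | C=C(C)[C@@H](CC=C(C)C)Cc1c(O)c(C=O)c(OCOC)c(CC=C(C)C)c1OCOC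
F2 | step 16 | 1-{2-hydroxy-3-[(S)-lavandulyl]-4,6-bis(methoxymethoxy)-5-prenylphenyl}ethanol | C=C(C)[C@@H](CC=C(C)C)Cc1c(O)c(C(C)O)c(OCOC)c(CC=C(C)C)c1OCOC
F3 | step 16 | 1-{2-hydroxy-3-[(S)-lavandulyl]-4,6-bis(methoxymethoxy)-5-prenylphenyl}ethanone | C=C(C)[C@@H](CC=C(C)C)Cc1c(O)c(C(C)=O)c(OCOC)c(CC=C(C)C)c1OCOC
F4 | step 16 | 2,4-bis(methoxymethoxy)benzaldehyde | COCOc1ccc(C=O)c(OCOC)c1
F5 | step 16 | (E)-3-[2,4-bis(methoxymethoxy)phenyl]-1-{2-hydroxy-3-[(S)-lavandulyl]-4,6-bis(methoxymethoxy)-5-prenylphenyl}prop-2-en-1-one | C=C(C)[C@@H](CC=C(C)C)Cc1c(O)c(C(=O)/C=C/c2ccc(OCOC)cc2OCOC)c(OCOC)c(CC=C(C)C)c1OCOC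
F6 | step 16 | 2'-O-tert-butyldimethylsilyl ether of F5 | C=C(C)[C@@H](CC=C(C)C)Cc1c(O[Si](C)(C)C(C)(C)C)c(C(=O)/C=C/c2ccc(OCOC)cc2OCOC)c(OCOC)c(CC=C(C)C)c1OCOC
F7 | step 16 | (2R,3S)-2,3-epoxy ketone from F6 | C=C(C)[C@@H](CC=C(C)C)Cc1c(O[Si](C)(C)C(C)(C)C)c(C(=O)[C@@H]3O[C@H]3c2ccc(OCOC)cc2OCOC)c(OCOC)c(CC=C(C)C)c1OCOC
F8 | step 16 | (2R,3S)-2,3-epoxy ketone with free 2'-OH | C=C(C)[C@@H](CC=C(C)C)Cc1c(O)c(C(=O)[C@@H]3O[C@H]3c2ccc(OCOC)cc2OCOC)c(OCOC)c(CC=C(C)C)c1OCOC
F9 | step 14 | [2,4-bis(methoxymethoxy)benzyl]triphenylphosphonium bromide | COCOc1ccc(C[P+](c2ccccc2)(c2ccccc2)c2ccccc2)c(OCOC)c1.[Br-]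
F10 | step 14 | 3-[2,4-bis(methoxymethoxy)benzylidene]-7-[(S)-lavandulyl]-4,6-bis(methoxymethoxy)-5-prenyl-1-benzofuran-2(3H)-one | C=C(C)[C@@H](CC=C(C)C)Cc1c2OC(=O)C(=Cc3ccc(OCOC)cc3OCOC)c2c(OCOC)c(CC=C(C)C)c1OCOC
F11 | step 9 | (R)-lavandulylzinc iodide | C=C(C)[C@@H](CC=C(C)C)C[Zn]I
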